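**Retrosynthetic overview**
1. Target 22 ⇐ bis-benzyl ether 21 (hydrogenolysis) ⇐ (Z)-3-butylidenephthalide 20 (enol-lactone hydrolysis unmasks the 2-pentanoylbenzoic acid).
2. Key C–C disconnection: the C(=O)–CH2 bond of the pentanoyl chain, made by intermolecular aldol addition of the C3 anion of phthalide 15 to butanal 16, followed by dehydration.
3. Diaryl ether C–O bond: Cu-catalysed Ullmann coupling of ring A phenol 6 with ring B bromophthalide 14.
4. Ring A phenol 6 comes from olivetol 1 (benzylation, Vilsmeier formylation, Baeyer–Villiger/methanolysis); ring B phthalide 14 comes from 3,5-dibromoanisole 7 (lithiation/carboxylation, esterification, Br–Mg exchange/formylation, reduction–lactonisation).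
5. Ring order: both benzene rings are bought; the only ring made is the lactone of 14 (step 7), carried as a masked keto acid and opened in step 11.

Assumption: the target has no stereocentre and the diaryl ether rotates freely, so it is achiral and is made simply as drawn; the only stereo-element on the way is the Z alkene of 20, which is destroyed in step 11.

**Route**

Step 1
Reactants: 1 olivetol (5-pentylbenzene-1,3-diol)
Product: 2 1,3-bis(benzyloxy)-5-pentylbenzene
Conditions: BnBr (2.3 equiv), K2CO3 (4 equiv), DMF, 60 °C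
Reagents that add atoms: benzyl bromide, BrCc1ccccc1
Why: Williamson ether synthesis protects both phenols as benzyl ethers, which survive every later acidic, basic and organometallic step and come off under neutral conditions at the end.

Step 2
Reactants: 2 1,3-bis(benzyloxy)-5-pentylbenzene
Product: 4 2,4-bis(benzyloxy)-6-pentylbenzaldehyde, via iminium chloride 3 (not isolated)
Conditions: POCl3 (1.3 equiv), DMF, 0 → 70 °C; then ice-water, 50 °C
Reagents that add atoms: N,N-dimethylformamide, CN(C)C=O; water, O
Why: Vilsmeier–Haack formylation of the resorcinol diether goes para to one benzyloxy group and ortho to the other, at the position next to the pentyl chain and not at the more crowded position between the two benzyloxy groups.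

Step 3
Reactants: 4 2,4-bis(benzyloxy)-6-pentylbenzaldehyde
Product: 6 2,4-bis(benzyloxy)-6-pentylphenol, via aryl formate 5 (not isolated)
Conditions: mCPBA (1.3 equiv), CH2Cl2, 0 °C → rt; then K2CO3 (cat.), MeOH, rt
Reagents that add atoms: 3-chloroperoxybenzoic acid (mCPBA), O=C(OO)c1cccc(Cl)c1
Why: Baeyer–Villiger (Dakin-type) oxidation works because the electron-rich aryl group migrates in preference to hydride, and mild methanolysis of the formate then frees the phenol after the peracid has been consumed.

Step 4
Reactants: 7 3,5-dibromoanisole (1,3-dibromo-5-methoxybenzene)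
Product: 9 2,6-dibromo-4-methoxybenzoic acid, via aryllithium 8 (not isolated)
Conditions: LiN(i-Pr)2 (LDA, commercial solution, 1.1 equiv), THF, −78 °C; CO2; then 1 M HCl
Reagents that add atoms: carbon dioxide, O=C=O
Why: Directed ortho-metalation with the non-nucleophilic amide base removes the most acidic proton, the one flanked by both bromines, without Br–Li exchange, and carboxylation of the aryllithium fixes the future CO2H carbon between the two halogens.

Step 5
Reactants: 9 2,6-dibromo-4-methoxybenzoic acid
Product: 10 methyl 2,6-dibromo-4-methoxybenzoate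
Conditions: MeI (1.5 equiv), K2CO3 (2 equiv), DMF, rt
Reagents that add atoms: iodomethane, CI
Why: Carboxylate O-alkylation (SN2 at methyl) esterifies the di-ortho-substituted acid without having to attack its hindered carbonyl.

Step 6
Reactants: 10 methyl 2,6-dibromo-4-methoxybenzoate
Product: 12 methyl 2-bromo-6-formyl-4-methoxybenzoate, via arylmagnesium chloride 11 (not isolated)
Conditions: i-PrMgCl·LiCl (1.1 equiv), THF, −20 °C; DMF (3 equiv), −20 °C → rt; then 1 M HCl
Reagents that add atoms: N,N-dimethylformamide, CN(C)C=O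
Why: Halogen–magnesium exchange (Knochel type) is assisted by the ortho ester and stops after one bromine because the arylmagnesium is deactivated; the substrate is symmetric so there is no regiochemical question, the hindered ester is not attacked, and Bouveault formylation with DMF gives the aldehyde.

Step 7
Reactants: 12 methyl 2-bromo-6-formyl-4-methoxybenzoate
Product: 14 7-bromo-5-methoxy-2-benzofuran-1(3H)-one (7-bromo-5-methoxyphthalide), via hydroxy ester 13 (not isolated)
Conditions: NaBH4 (1 equiv), MeOH/THF, 0 °C → rt; then 1 M HCl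
Reagents that add atoms: none
Why: Chemoselective borohydride reduction of the aldehyde gives a benzylic alcohol that closes onto the neighbouring ester (five-membered lactonisation), so the lactone carbonyl is unambiguously the carbon next to the bromide.

Step 8
Reactants: 6 2,4-bis(benzyloxy)-6-pentylphenol; 14 7-bromo-5-methoxy-2-benzofuran-1(3H)-one
Product: 15 7-[2,4-bis(benzyloxy)-6-pentylphenoxy]-5-methoxy-2-benzofuran-1(3H)-one
Conditions: CuI (10 mol%), picolinic acid (20 mol%), K3PO4 (2 equiv), DMSO, 90 °C, Ar
Reagents that add atoms: none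
Why: Ullmann-type diaryl ether coupling with the CuI/picolinic acid system is suited to ortho-substituted phenols and ortho-carbonyl aryl bromides, and the phthalide has no proton acidic enough for K3PO4 and re-closes on work-up if it is opened.

Step 9
Reactants: 15 7-[2,4-bis(benzyloxy)-6-pentylphenoxy]-5-methoxy-2-benzofuran-1(3H)-one; 16 butanal
Product: 18 7-[2,4-bis(benzyloxy)-6-pentylphenoxy]-3-(1-hydroxybutyl)-5-methoxy-2-benzofuran-1(3H)-one (diastereomer mixture), via lithiated phthalide 17 (not isolated)
Conditions: LiN(i-Pr)2 (LDA, commercial solution, 1.1 equiv), THF, −78 °C, 15 min; butanal (1.5 equiv), −78 °C; AcOH quench at −78 °C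
Reagents that add atoms: none
Why: Intermolecular aldol addition: the C3 carbanion of the phthalide (an ester enolate delocalised through the arene onto the lactone carbonyl) adds to butanal and forms the future C(=O)–CH2 bond; the two new stereocentres are formed without control and both are erased in steps 10 and 11.

Step 10
Reactants: 18 7-[2,4-bis(benzyloxy)-6-pentylphenoxy]-3-(1-hydroxybutyl)-5-methoxy-2-benzofuran-1(3H)-one
Product: 20 (3Z)-7-[2,4-bis(benzyloxy)-6-pentylphenoxy]-3-butylidene-5-methoxy-2-benzofuran-1(3H)-one, via mesylate 19 (not isolated)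
Conditions: MsCl (1.5 equiv), Et3N (3 equiv), CH2Cl2, 0 °C; then DBU (2 equiv), rt
Reagents that add atoms: none
Why: Mesylation followed by E1cB elimination through the acidic C3–H gives the conjugated alkylidenephthalide, mainly the thermodynamically preferred Z isomer (propyl away from the arene C4–H); the geometry does not matter for the next step.

Step 11
Reactants: 20 (3Z)-7-[2,4-bis(benzyloxy)-6-pentylphenoxy]-3-butylidene-5-methoxy-2-benzofuran-1(3H)-one
Product: 21 2-[2,4-bis(benzyloxy)-6-pentylphenoxy]-4-methoxy-6-pentanoylbenzoic acid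
Conditions: LiOH (3 equiv), THF/MeOH/H2O, 40 °C; then 1 M HCl to pH 2
Reagents that add atoms: lithium hydroxide (aqueous), [Li+].[OH-]
Why: Saponification of the enol lactone releases a carboxylate and an enolate that tautomerises to the butyl ketone, the standard way from a 3-alkylidenephthalide to a 2-acylbenzoic acid (which may sit partly as its ring-chain lactol tautomer).

Step 12
Reactants: 21 2-[2,4-bis(benzyloxy)-6-pentylphenoxy]-4-methoxy-6-pentanoylbenzoic acid
Product: 22 2-(2,4-dihydroxy-6-pentylphenoxy)-4-methoxy-6-pentanoylbenzoic acid (target)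
Conditions: H2 (1 atm), 10% Pd/C, EtOAc, rt, monitored and stopped at full debenzylation
Reagents that add atoms: none
Why: Catalytic hydrogenolysis cleaves the two aryl benzyl ethers much faster than it reduces the aryl ketone at 1 atm in neutral EtOAc, and the aryl methyl ether, diaryl ether and acid are inert.

**Compound list**
1 | olivetol (5-pentylbenzene-1,3-diol) | CCCCCc1cc(O)cc(O)c1 | starting material
2 | 1,3-bis(benzyloxy)-5-pentylbenzene | CCCCCc1cc(OCc2ccccc2)cc(OCc2ccccc2)c1 | intermediate
3 | N-{[2,4-bis(benzyloxy)-6-pentylphenyl]methylidene}-N-methylmethanaminium chloride (iminium chloride) | CCCCCc1cc(OCc2ccccc2)cc(OCc2ccccc2)c1C=[N+](C)C.[Cl-] | intermediate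
4 | 2,4-bis(benzyloxy)-6-pentylbenzaldehyde | CCCCCc1cc(OCc2ccccc2)cc(OCc2ccccc2)c1C=O | intermediate
5 | 2,4-bis(benzyloxy)-6-pentylphenyl formate | CCCCCc1cc(OCc2ccccc2)cc(OCc2ccccc2)c1OC=O | intermediate
6 | 2,4-bis(benzyloxy)-6-pentylphenol | CCCCCc1cc(OCc2ccccc2)cc(OCc2ccccc2)c1O | intermediate
7 | 3,5-dibromoanisole (1,3-dibromo-5-methoxybenzene) | COc1cc(Br)cc(Br)c1 | starting material
8 | (2,6-dibromo-4-methoxyphenyl)lithium | COc1cc(Br)c([Li])c(Br)c1 | intermediate
9 | 2,6-dibromo-4-methoxybenzoic acid | COc1cc(Br)c(C(=O)O)c(Br)c1 | intermediate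
10 | methyl 2,6-dibromo-4-methoxybenzoate | COC(=O)c1c(Br)cc(OC)cc1Br | intermediate
11 | [3-bromo-5-methoxy-2-(methoxycarbonyl)phenyl]magnesium chloride | COC(=O)c1c(Br)cc(OC)cc1[Mg]Cl | intermediate
12 | methyl 2-bromo-6-formyl-4-methoxybenzoate | COC(=O)c1c(Br)cc(OC)cc1C=O | intermediate
13 | methyl 2-bromo-6-(hydroxymethyl)-4-methoxybenzoate | COC(=O)c1c(Br)cc(OC)cc1CO | intermediate
14 | 7-bromo-5-methoxy-2-benzofuran-1(3H)-one (7-bromo-5-methoxyphthalide) | O=C1OCc2cc(OC)cc(Br)c12 | intermediate
15 | 7-[2,4-bis(benzyloxy)-6-pentylphenoxy]-5-methoxy-2-benzofuran-1(3H)-one | CCCCCc1cc(OCc2ccccc2)cc(OCc2ccccc2)c1Oc1cc(OC)cc2c1C(=O)OC2 | intermediate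
16 | butanal | CCCC=O | starting material
17 | 3-lithio derivative of 15 (lithiated phthalide) | CCCCCc1cc(OCc2ccccc2)cc(OCc2ccccc2)c1Oc1cc(OC)cc2c1C(=O)OC2[Li] | intermediate
18 | 7-[2,4-bis(benzyloxy)-6-pentylphenoxy]-3-(1-hydroxybutyl)-5-methoxy-2-benzofuran-1(3H)-one (racemic, both diastereomers) | CCCCCc1cc(OCc2ccccc2)cc(OCc2ccccc2)c1Oc1cc(OC)cc2c1C(=O)OC2C(O)CCC | intermediate
19 | 1-{4-[2,4-bis(benzyloxy)-6-pentylphenoxy]-6-methoxy-3-oxo-1,3-dihydro-2-benzofuran-1-yl}butyl methanesulfonate | CCCCCc1cc(OCc2ccccc2)cc(OCc2ccccc2)c1Oc1cc(OC)cc2c1C(=O)OC2C(CCC)OS(C)(=O)=O | intermediate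
20 | (3Z)-7-[2,4-bis(benzyloxy)-6-pentylphenoxy]-3-butylidene-5-methoxy-2-benzofuran-1(3H)-one | CCCCCc1cc(OCc2ccccc2)cc(OCc2ccccc2)c1Oc1cc(OC)cc2c1C(=O)O/C2=C\CCC | intermediate
21 | 2-[2,4-bis(benzyloxy)-6-pentylphenoxy]-4-methoxy-6-pentanoylbenzoic acid | CCCCCc1cc(OCc2ccccc2)cc(OCc2ccccc2)c1Oc1cc(OC)cc(C(=O)CCCC)c1C(=O)O | intermediate
22 | 2-(2,4-dihydroxy-6-pentylphenoxy)-4-methoxy-6-pentanoylbenzoic acid | CCCCCc1cc(O)cc(O)c1Oc1cc(OC)cc(C(=O)CCCC)c1C(=O)O | target

**Step count and risks**

Total steps: 12. Longest linear sequence: 9 steps (7 → 22, steps 4 to 12); the olivetol branch (steps 1 to 3) joins at step 8.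

Most likely to fail, 1: step 8 (Ullmann coupling of a 2,6-disubstituted phenol with an ortho-carbonyl bromide). The fallback sets out from 9 (together with 6) and comes back to the route at 15. It moves the C–O coupling onto the free acid, where the ortho-carboxylate binds copper and accelerates displacement of the neighbouring bromide. Phenol 6 and excess 9 with Cu powder, CuI and K2CO3 in DMF at 110 °C give 2-[2,4-bis(benzyloxy)-6-pentylphenoxy]-6-bromo-4-methoxybenzoic acid F1. MeI/K2CO3 then gives methyl 2-[2,4-bis(benzyloxy)-6-pentylphenoxy]-6-bromo-4-methoxybenzoate F2. Exchange with i-PrMgCl·LiCl turns F2 into the arylmagnesium chloride F3, which DMF formylates to methyl 2-[2,4-bis(benzyloxy)-6-pentylphenoxy]-6-formyl-4-methoxybenzoate F4. NaBH4 reduces F4 to the hydroxymethyl ester F5, which lactonises to 15.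

Most likely to fail, 2: step 9 (the lithiated phthalide may self-condense or enolise butanal). The fallback sets out from 10 (through 11, generated as in step 6) and comes back to the route at 21, so 14 to 20 are bypassed. Arylmagnesium 11 is acylated with N-methoxy-N-methylpentanamide to give methyl 2-bromo-4-methoxy-6-pentanoylbenzoate F6. Aqueous LiOH, helped by the neighbouring ketone, hydrolyses F6 to 2-bromo-4-methoxy-6-pentanoylbenzoic acid F7. The carboxylate-assisted Ullmann coupling of F7 with 6 (Cu powder, CuI, K2CO3, DMF, 110 °C) then gives 21 directly; the carboxylate form is used because a keto ester could cyclise to an indanedione under the coupling base.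

Most likely to fail, 3: step 12 (over-reduction of the aryl ketone or of its lactol form during hydrogenolysis). The fallback sets out from 21 and comes back at 22. It replaces reductive cleavage by Lewis-acid debenzylation with a cation scavenger: BCl3 (4 equiv) and pentamethylbenzene (6 equiv) in CH2Cl2 at −78 °C, then MeOH quench. This leaves the ketone, the acid and the non-chelated aryl methyl ether untouched and makes no new compound (F0).

**Further compounds**
F1 | step 8 | 2-[2,4-bis(benzyloxy)-6-pentylphenoxy]-6-bromo-4-methoxybenzoic acid | CCCCCc1cc(OCc2ccccc2)cc(OCc2ccccc2)c1Oc1cc(OC)cc(Br)c1C(=O)O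
F2 | step 8 | methyl 2-[2,4-bis(benzyloxy)-6-pentylphenoxy]-6-bromo-4-methoxybenzoate | CCCCCc1cc(OCc2ccccc2)cc(OCc2ccccc2)c1Oc1cc(OC)cc(Br)c1C(=O)OC
F3 | step 8 | {3-[2,4-bis(benzyloxy)-6-pentylphenoxy]-5-methoxy-2-(methoxycarbonyl)phenyl}magnesium chloride | CCCCCc1cc(OCc2ccccc2)cc(OCc2ccccc2)c1Oc1cc(OC)cc([Mg]Cl)c1C(=O)OC
F4 | step 8 | methyl 2-[2,4-bis(benzyloxy)-6-pentylphenoxy]-6-formyl-4-methoxybenzoate | CCCCCc1cc(OCc2ccccc2)cc(OCc2ccccc2)c1Oc1cc(OC)cc(C=O)c1C(=O)OC
F5 | step 8 | methyl 2-[2,4-bis(benzyloxy)-6-pentylphenoxy]-6-(hydroxymethyl)-4-methoxybenzoate | CCCCCc1cc(OCc2ccccc2)cc(OCc2ccccc2)c1Oc1cc(OC)cc(CO)c1C(=O)OC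
F6 | step 9 | methyl 2-bromo-4-methoxy-6-pentanoylbenzoate | CCCCC(=O)c1cc(OC)cc(Br)c1C(=O)OC
F7 | step 9 | 2-bromo-4-methoxy-6-pentanoylbenzoic acid | CCCCC(=O)c1cc(OC)cc(Br)c1C(=O)O
F0 | step 12 | none | none
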